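The route rests on cutting the aryl–oxygen bond between C5 of the catechol ring (ring C; C1 carries the ethano bridge, C3 and C4 the hydroxyls) and the oxygen on the para-phenylene ring (ring D). C5 sits beside the C4 oxygen and meta to C1, exactly the bromine position of 5-bromoveratraldehyde. The key step is a copper-catalysed Ullmann macrocyclisation in which the only free phenol of an open-chain, O-methylated bis(bibenzyl) monoether displaces this bromide and closes the 19-membered ring in one operation. The precursor comes from two Wittig olefinations, one Chan–Lam etherification and a halogen-sparing diimide reduction; global O-demethylation finishes the synthesis.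

Key step: step 8

Remark on the chemistry: ring A is the 4-hydroxy-3-aryloxyphenyl ring and ring B the meta-phenylene ring; the target has no stereocentre; both Wittig products are expected as E/Z mixtures that converge in step 6, so their SMILES are written without alkene geometry.

Step 1
Reactants: 1 3-hydroxybenzyl alcohol
Product: 2 (3-hydroxybenzyl)triphenylphosphonium bromide
Conditions: PPh3·HBr, MeCN, reflux
Reagents that add atoms: triphenylphosphine hydrobromide, [Br-].c1ccc(cc1)[PH+](c1ccccc1)c1ccccc1
Why: Direct phosphonium salt formation by nucleophilic substitution: the acid ionises the benzylic alcohol and PPh3 captures the benzylic carbon, while the phenolic OH is inert and needs no protection.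

Step 2
Reactants: 2 (3-hydroxybenzyl)triphenylphosphonium bromide; 3 3-bromo-4,5-dimethoxybenzaldehyde (5-bromoveratraldehyde)
Product: 4 3-[2-(3-bromo-4,5-dimethoxyphenyl)ethenyl]phenol (E/Z mixture)
Conditions: KOtBu (2.2 equiv), THF, 0 °C to rt; then aq NH4Cl
Reagents that add atoms: none
Why: Wittig olefination with two equivalents of base; the meta-oxido ylide cannot expel PPh3 as a quinone methide and should condense cleanly with the aldehyde, KOtBu leaves the aryl bromide alone, and the alkene geometry is irrelevant because step 6 saturates it (no stereocentre is formed).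

Step 3
Reactants: 4 3-[2-(3-bromo-4,5-dimethoxyphenyl)ethenyl]phenol; 5 (5-formyl-2-methoxyphenyl)boronic acid
Product: 6 3-{3-[2-(3-bromo-4,5-dimethoxyphenyl)ethenyl]phenoxy}-4-methoxybenzaldehyde (E/Z mixture)
Conditions: Cu(OAc)2 (1.5 equiv), pyridine, 4 Å MS, CH2Cl2, air, rt
Reagents that add atoms: none
Why: Chan–Lam oxidative O-arylation (transmetalation of the boronic acid to the copper(II) phenoxide, then C–O reductive elimination from Cu(III)) runs at room temperature, where the ring C bromide, the alkene and the aldehyde should stay untouched, which an Ullmann coupling with a second aryl bromide could not guarantee.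

Step 4
Reactants: 7 4-(benzyloxy)benzyl chloride
Product: 8 [4-(benzyloxy)benzyl]triphenylphosphonium chloride
Conditions: PPh3, toluene, reflux
Reagents that add atoms: triphenylphosphine, c1ccc(cc1)P(c1ccccc1)c1ccccc1
Why: SN2 quaternisation of triphenylphosphine by a reactive benzylic chloride; the salt should crystallise from toluene.

Step 5
Reactants: 6 3-{3-[2-(3-bromo-4,5-dimethoxyphenyl)ethenyl]phenoxy}-4-methoxybenzaldehyde; 8 [4-(benzyloxy)benzyl]triphenylphosphonium chloride
Product: 9 bis-stilbene: 5-[2-(3-{5-[2-(4-benzyloxyphenyl)ethenyl]-2-methoxyphenoxy}phenyl)ethenyl]-1-bromo-2,3-dimethoxybenzene (E/Z mixture at both alkenes)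
Conditions: KOtBu, THF, 0 °C to rt
Reagents that add atoms: none
Why: Wittig olefination of the ring A aldehyde with a semi-stabilised benzylic ylide; the base is compatible with the aryl bromide, the benzyl ether and the diaryl ether, and the mixed geometry is removed in step 6.

Step 6
Reactants: 9 bis-stilbene
Product: 10 5-[2-(3-{5-[2-(4-benzyloxyphenyl)ethyl]-2-methoxyphenoxy}phenyl)ethyl]-1-bromo-2,3-dimethoxybenzene
Conditions: TsNHNH2 (excess, in portions), NaOAc, DME/H2O, reflux
Reagents that add atoms: none
Why: Diimide reduction: HN=NH released from the sulfonyl hydrazide transfers H2 to both C=C bonds in a concerted syn fashion and should leave the C–Br bond and the benzyl ether intact, which hydrogenation over palladium would not.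

Step 7
Reactants: 10 bis(bibenzyl) benzyl ether
Product: 11 4-{2-[3-(3-{2-(3-bromo-4,5-dimethoxyphenyl)ethyl}phenoxy)-4-methoxyphenyl]ethyl}phenol
Conditions: BCl3, pentamethylbenzene, CH2Cl2, −78 °C; then aq NaHCO3
Reagents that add atoms: none
Why: Lewis-acid debenzylation with a cation scavenger: BCl3 activates the benzyl ether and pentamethylbenzene traps the benzyl cation by Friedel–Crafts alkylation, and at −78 °C the three aryl methyl ethers, the diaryl ether and the aryl bromide should survive.

Step 8
Reactants: 11 4-{2-[3-(3-{2-(3-bromo-4,5-dimethoxyphenyl)ethyl}phenoxy)-4-methoxyphenyl]ethyl}phenol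
Product: 12 tri-O-methyl macrocycle (the target with its three hydroxyls as methyl ethers)
Conditions: CuI, N,N-dimethylglycine·HCl, Cs2CO3, 1,4-dioxane, 100 °C, slow addition of 11, about 2 mM
Reagents that add atoms: none
Why: Ullmann-type copper-catalysed O-arylation: Cs2CO3 forms the ring D phenoxide, which binds the glycine-ligated Cu(I); oxidative addition into the C5–Br bond of ring C and C–O reductive elimination from Cu(III) give the diaryl ether and return Cu(I). The closest known reaction type is the intramolecular Ullmann diaryl ether synthesis used to close diaryl ether cyclophanes and macrocycles. The one ring closed is the 19-membered macrocycle, formed by end-to-end macrocyclisation through C(sp2)–O bond formation (Baldwin descriptors do not apply); the two flexible CH2CH2 bridges and the meta/meta/meta/para arene geometry should keep it nearly strain-free. No stereocentre is formed. The step needs intramolecular over intermolecular O-arylation, secured by slow addition to high dilution, and chemoselectivity, secured because 11 holds one free OH and one C–halogen bond whose position fixes the new bond at C5 rather than C2 or C6; the C4 methoxy group beside the bromide should not block oxidative addition under amino-acid-ligated copper.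

Step 9
Reactants: 12 tri-O-methyl macrocycle
Product: 13 target macrocyclic bis(bibenzyl) diether triol (CNP0495401.0)
Conditions: BBr3, CH2Cl2, −78 °C to rt; then H2O, under argon
Reagents that add atoms: none
Why: Lewis-acid cleavage of aryl methyl ethers (boron coordination, then SN2 attack of bromide on methyl) should free all three phenols, while the two diaryl ether bonds have no carbon open to SN2 attack and should survive; argon protects the catechol from air oxidation.

Compound list
1 | 3-hydroxybenzyl alcohol | OCc1cccc(O)c1 | starting material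
2 | (3-hydroxybenzyl)triphenylphosphonium bromide | [Br-].Oc1cccc(C[P+](c2ccccc2)(c2ccccc2)c2ccccc2)c1 | intermediate
3 | 3-bromo-4,5-dimethoxybenzaldehyde | COc1cc(C=O)cc(Br)c1OC | starting material
4 | 3-[2-(3-bromo-4,5-dimethoxyphenyl)ethenyl]phenol (E/Z mixture) | COc1cc(C=Cc2cccc(O)c2)cc(Br)c1OC | intermediate
5 | (5-formyl-2-methoxyphenyl)boronic acid | COc1ccc(C=O)cc1B(O)O | starting material
6 | 3-{3-[2-(3-bromo-4,5-dimethoxyphenyl)ethenyl]phenoxy}-4-methoxybenzaldehyde (E/Z mixture) | COc1ccc(C=O)cc1Oc1cccc(C=Cc2cc(OC)c(OC)c(Br)c2)c1 | intermediate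
7 | 4-(benzyloxy)benzyl chloride | ClCc1ccc(OCc2ccccc2)cc1 | starting material
8 | [4-(benzyloxy)benzyl]triphenylphosphonium chloride | [Cl-].c1ccc(COc2ccc(C[P+](c3ccccc3)(c3ccccc3)c3ccccc3)cc2)cc1 | intermediate
9 | bis-stilbene, 5-[2-(3-{5-[2-(4-benzyloxyphenyl)ethenyl]-2-methoxyphenoxy}phenyl)ethenyl]-1-bromo-2,3-dimethoxybenzene (E/Z mixture) | COc1ccc(C=Cc2ccc(OCc3ccccc3)cc2)cc1Oc1cccc(C=Cc2cc(OC)c(OC)c(Br)c2)c1 | intermediate
10 | 5-[2-(3-{5-[2-(4-benzyloxyphenyl)ethyl]-2-methoxyphenoxy}phenyl)ethyl]-1-bromo-2,3-dimethoxybenzene | COc1ccc(CCc2ccc(OCc3ccccc3)cc2)cc1Oc1cccc(CCc2cc(OC)c(OC)c(Br)c2)c1 | intermediate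
11 | 4-{2-[3-(3-{2-(3-bromo-4,5-dimethoxyphenyl)ethyl}phenoxy)-4-methoxyphenyl]ethyl}phenol | COc1ccc(CCc2ccc(O)cc2)cc1Oc1cccc(CCc2cc(OC)c(OC)c(Br)c2)c1 | intermediate
12 | tri-O-methyl macrocycle | COc1ccc2cc1Oc1cccc(c1)CCc1cc(OC)c(OC)c(c1)Oc1ccc(cc1)CC2 | intermediate
13 | target macrocyclic bis(bibenzyl) diether triol (CNP0495401.0) | Oc1ccc2cc1Oc1cccc(c1)CCc1cc(O)c(O)c(c1)Oc1ccc(cc1)CC2 | target

Total step count: 9. Longest linear sequence: 8 steps (steps 1, 2, 3, 5, 6, 7, 8, 9, from 3-hydroxybenzyl alcohol); step 4 is a one-step side branch.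

Steps most likely to fail

Step 8 (key macrocyclisation). Intermolecular O-arylation may outrun ring closure and give oligomers, or oxidative addition at the electron-rich bromide may stall and the bromine be lost reductively. The fallback reverses the polarity of ring C and closes the same C5–O bond oxidatively; it sets out from compound 10 and comes back at compound 12. Palladium-catalysed Miyaura borylation of 10 (B2pin2, Pd(dppf)Cl2, KOAc, dioxane, 90 °C) should give the benzyl-protected pinacol boronate F1. With no halogen left, hydrogenolysis (H2, Pd/C, EtOAc) should free the ring D phenol and give the phenol pinacol boronate F2. An intramolecular Chan–Lam coupling of F2 (Cu(OAc)2, pyridine, B(OH)3, 4 Å MS, MeCN, air, 60 °C, high dilution) should then give 12.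

Step 3 (Chan–Lam etherification). Transmetalation of the ortho-methoxylated boronic acid may be slow, so that protodeboronation and oxidative homocoupling consume it while phenol 4 stays unreacted. The fallback makes the ring A–ring B ether by Ullmann coupling before any ring C bromide is in the molecule. It sets out from compound 8, joined by the new commercial materials isovanillin (COc1ccc(C=O)cc1O) and 3-bromobenzyl alcohol (OCc1cccc(Br)c1) and later by 3, and comes back at compound 9. Ullmann coupling of isovanillin with 3-bromobenzyl alcohol (CuI, N,N-dimethylglycine, Cs2CO3, dioxane, 90 °C) should give the diaryl ether aldehyde–alcohol F3. Wittig reaction of F3 with 8 (KOtBu, THF) should give the stilbene benzylic alcohol F4. PPh3·HBr in refluxing MeCN should turn F4 into the phosphonium bromide F5, and Wittig reaction of F5 with aldehyde 3 (KOtBu, THF) should give 9.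

Step 7 (debenzylation). The Lewis acid may also cleave a methyl ether, most likely on the vicinal dimethoxy ring C, or the benzyl cation may re-alkylate an electron-rich ring. The fallback changes the ring D protecting group to a fluoride-labile silyl ether; it sets out from compound 6 and comes back at compound 11. Commercial 4-(tert-butyldimethylsilyloxy)benzyl alcohol (CC(C)(C)[Si](C)(C)Oc1ccc(CO)cc1) should give with CBr4/PPh3 in CH2Cl2 the silyloxybenzyl bromide F6, and PPh3 in toluene should convert it into the silyloxybenzyl phosphonium bromide F7. Wittig reaction of F7 with 6 (LiHMDS, THF, −78 °C to rt) should give the silyl-protected bis-stilbene F8. Diimide reduction as in step 6 should give the silyl-protected bis(bibenzyl) F9, and TBAF in THF at 0 °C should then give 11.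

Further compounds
F1 | step 8 | 2-{5-[2-(3-{5-[2-(4-benzyloxyphenyl)ethyl]-2-methoxyphenoxy}phenyl)ethyl]-2,3-dimethoxyphenyl}-4,4,5,5-tetramethyl-1,3,2-dioxaborolane | COc1ccc(CCc2ccc(OCc3ccccc3)cc2)cc1Oc1cccc(CCc2cc(OC)c(OC)c(B3OC(C)(C)C(C)(C)O3)c2)c1
F2 | step 8 | 4-{2-[3-(3-{2-[3,4-dimethoxy-5-(4,4,5,5-tetramethyl-1,3,2-dioxaborolan-2-yl)phenyl]ethyl}phenoxy)-4-methoxyphenyl]ethyl}phenol | COc1ccc(CCc2ccc(O)cc2)cc1Oc1cccc(CCc2cc(OC)c(OC)c(B3OC(C)(C)C(C)(C)O3)c2)c1
F3 | step 3 | 3-[3-(hydroxymethyl)phenoxy]-4-methoxybenzaldehyde | COc1ccc(C=O)cc1Oc1cccc(CO)c1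
F4 | step 3 | (3-{5-[2-(4-benzyloxyphenyl)ethenyl]-2-methoxyphenoxy}phenyl)methanol (E/Z mixture) | COc1ccc(C=Cc2ccc(OCc3ccccc3)cc2)cc1Oc1cccc(CO)c1
F5 | step 3 | (3-{5-[2-(4-benzyloxyphenyl)ethenyl]-2-methoxyphenoxy}benzyl)triphenylphosphonium bromide (E/Z mixture) | [Br-].COc1ccc(C=Cc2ccc(OCc3ccccc3)cc2)cc1Oc1cccc(C[P+](c2ccccc2)(c2ccccc2)c2ccccc2)c1
F6 | step 7 | 4-(tert-butyldimethylsilyloxy)benzyl bromide | CC(C)(C)[Si](C)(C)Oc1ccc(CBr)cc1
F7 | step 7 | [4-(tert-butyldimethylsilyloxy)benzyl]triphenylphosphonium bromide | [Br-].CC(C)(C)[Si](C)(C)Oc1ccc(C[P+](c2ccccc2)(c2ccccc2)c2ccccc2)cc1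
F8 | step 7 | silyl-protected bis-stilbene, tert-butyl(4-{2-[3-(3-{2-(3-bromo-4,5-dimethoxyphenyl)ethenyl}phenoxy)-4-methoxyphenyl]ethenyl}phenoxy)dimethylsilane (E/Z mixture) | COc1ccc(C=Cc2ccc(O[Si](C)(C)C(C)(C)C)cc2)cc1Oc1cccc(C=Cc2cc(OC)c(OC)c(Br)c2)c1
F9 | step 7 | silyl-protected bis(bibenzyl), tert-butyl(4-{2-[3-(3-{2-(3-bromo-4,5-dimethoxyphenyl)ethyl}phenoxy)-4-methoxyphenyl]ethyl}phenoxy)dimethylsilane | COc1ccc(CCc2ccc(O[Si](C)(C)C(C)(C)C)cc2)cc1Oc1cccc(CCc2cc(OC)c(OC)c(Br)c2)c1
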